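The runs were computed on assumed constants, noise included.

Start from the leftover: give each L in west, south and south-east its one Q, and 18.5 mM of Q stays over. Call this the spare Q, the stoichiometric excess over L.

| flask | L | Q | temperature | remark | time |
|---|---|---|---|---|---|
| summer | 37 mM | 83 mM | 35 °C | run made earlier |  |
| west | 37 mM | 55.5 mM | 35 °C |  | 2.0 h |
| south | 37 mM | 55.5 mM | 60 °C |  | 2.0 h |
| south-east | 37 mM | 55.5 mM | 85 °C |  | 2.0 h |

- summer (time / min: G / %): 2.50: 19; 5.00: 36; 8.00: 45; 10.0: 48; 12.0: 54

(each reading ± 2 percentage points)

- a species is counted by the L in it: one D counts as two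
- amounts and yields of G count D too
- what was read earlier has a scatter of 2 percentage points, one standard deviation
- steps thought possible: L + Q -> G; Q -> X; 2 Q -> E; L + G <-> D
- the earlier runs do not show what temperature does; that part of a forecast is a guess
- in an amount of G, one D counts as one G

- which flask leads in amount of G, in percent of the L charged ("all alike" within 1.5 percentage points) (west / south / south-east / all alike)
- how much G is there at the end, in percent of the L charged: west
- how much G is there at the end, in percent of the L charged: south
- how much G is there at the end, in percent of the L charged: south-east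

Read the summer rows down. The reading at 12.0 min stands at 54%, so G has by then taken about 20.0 mM of Q, against a spare of 46.0 mM in that run. These rows carry a scatter of 2 percentage points and read G, not Q.

So reckon from both ends. If no Q is lost, G can reach 100 % with the spare Q untouched. If Q is lost, count U, the Q not in G, whether wasted or unused. Each G costs one Q, so G is the charge of Q less U, and the first 18.5 mM of U costs no G. Each mM of U beyond that comes off G.

Heat is a guess here: expect U to grow with temperature and G to fall from west to south-east, with no figure to commit to.

The forecast names west as leader, with 63% for west, 57% for south and 49% for south-east: “G therefore stops at a plateau set by selectivity”.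

The flasks give 77.4% for west, 65.1% for south and 44.7% for south-east, so west leads.

    L + Q → G (k = 1.33 L mol⁻¹ min⁻¹, Ea = 57.0 kJ mol⁻¹)
    Q → X (k = 0.00408 min⁻¹, Ea = 105 kJ mol⁻¹)
    2 Q → E (k = 0.330 L mol⁻¹ min⁻¹, Ea = 62.0 kJ mol⁻¹)
    L + G ⇌ D, settled at all times (K = 13.0 L mol⁻¹, ΔH = 9.00 kJ mol⁻¹)
    (constants at 35 °C)

In south-east, half the turnover to X was done by 0.314 min and half to E by 0.135 min, and Q stood at 0% at 1.00 h, with G at 44.7% then and 44.7% at 2.00 h. In west, Q still stood at 12.4% at 1.00 h while G went from 70.8% to 77.4% by 2.00 h. South-east's U is 38.9 mM, which is 55.3% of the L charge beyond the spare. The forecast and west part on U: 32.2 mM against 26.9 mM.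

The neighbour of south-east with 140 mM of Q has a spare of 103 mM, but its U is 114 mM, which is 31.1% of the L charge beyond the spare. That neighbour gives 68.9%.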